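- I time the L.

| flask | L | X | remark | time |
|---|---|---|---|---|
| larch | 0.20 M (fed, over 20 s) | 36 µM | run made earlier; the fed solution adds 0.25 times the starting volume |  |
| Tuesday's | 0.80 M (fed, over 20 s) | 36 µM | the fed solution adds 0.25 times the starting volume | 3.0 min |
| Sunday's | 0.18 M (fed, over 6.0 s) | 25 µM | the fed solution adds 0.25 times the starting volume | 3.0 min |
| Wednesday's | 0.18 M (fed, over 20 s) | 36 µM | the fed solution adds 0.25 times the starting volume | 3.0 min |
| Monday's | 0.40 M (fed, over 5.0 s) | 36 µM | the fed solution adds 0.25 times the starting volume | 3.0 min |
| Friday's | 0.10 M (fed, over 10 s) | 80 µM | the fed solution adds 0.25 times the starting volume | 3.0 min |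
| Thursday's | 0.18 M (fed, over 20 s) | 20 µM | the fed solution adds 0.25 times the starting volume | 3.0 min |

larch run (percent of the L charged)

| time / s | Q / % | L / % |
|---|---|---|
| 10.0 | 7.9 | 42.0 |
| 15.0 | 12.1 | 62.1 |
| 25.0 | 20.6 | 78.3 |
| 40.0 | 32.9 | 62.9 |

(readings scatter by 0.3 percentage points)

- amounts are per litre of the starting volume; all of the dose is in the solution fed
- steps thought possible: X + Q -> X + Z; Q <-> D; G -> X + Q; L + X <-> G
- percentages count the whole charge, also what has not yet gone in
- no earlier run changes the charge of X; that part of a forecast is a guess

1. the flasks by amount of Q, in percent of the L charged, highest first, at 3.0 min (Tuesday's / Sunday's / Wednesday's / Monday's / Friday's / Thursday's)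
2. the same order at 40 s (Tuesday's / Sunday's / Wednesday's / Monday's / Friday's / Thursday's)
3. the amount of Q, in percent of the L charged of the flask you put first, at 3.0 min
4. the amount of Q, in percent of the L charged of the flask you put last, at 3.0 min

- In the larch run the feed has ended by 25.0 s, and L falls from 78.3 % then to 62.9 % at 40.0 s, each reading good to 0.3 percentage points.
- Per X charged, that slope reads as a turnover number of 57.0 s⁻¹.
- I replace the curve by this steady rate. Thursday's then needs 158 s, its clearing time: the charge of L over the turnover number times the charge of X.
- I check that replacement. The mean over the whole larch run reads 51.5 s⁻¹, lower than the slope, and it gives Thursday's 175 s, still under 3.0 min.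
- First setting, the charge of L: by hand, with X held, the clearing time lengthens in proportion. Wednesday's takes 87.7 s and Monday's 195 s.
- Tuesday's takes 390 s, longer than 3.0 min, so I expect about 46.2 % of its L to have turned over by then.
- Second setting, the charge of X: by hand, with L held, the clearing time shortens in proportion, giving Sunday's 126 s. Friday's has less L as well and gets 21.9 s. No earlier run changes X, so this proportion is a guess.
- Third setting, the feed time: Friday's feed of 10 s is shorter than its clearing time, so I expect it to move little at 3.0 min.
- At 40 s I expect Q to follow the clearing times, shortest first.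
- Once its L is gone, I expect a flask to have its X free of G, and the step X + Q → X + Z, if it runs, can then use that X. The larch readings hold neither Z nor D, so I give no figure for it.
- I rank by how long and how much X can meet Q. Friday's clears soonest and has the most X, so I put it last at 3.0 min. Thursday's clears just before 3.0 min and has the least X, so I put it first.
- The forecast says Thursday's > Monday's > Sunday's > Wednesday's > Friday's > Tuesday's at 3.0 min and Friday's > Wednesday's > Sunday's > Thursday's > Monday's > Tuesday's at 40 s, with 60 % first and 28 % last, holding that “the enzyme is nearly saturated and zero order in L”; my last place differs.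

- Thursday's comes first with 56.3 % and Friday's last with 1.57 %, in the order Thursday's > Monday's > Sunday's > Tuesday's > Wednesday's > Friday's at 3.0 min and Friday's > Wednesday's > Sunday's > Thursday's > Monday's > Tuesday's at 40 s. At 3.00 min Friday's holds 77.7 % of its L charged as Z, with 100 % of its X free. Thursday's clearing time of 158 s falls before 3.0 min, yet 3.63 % of its L is still there and G holds 45.4 % of its X. I read Thursday's clearing time as the start of a tail.

    X + Q → X + Z (k = 370 M⁻¹ s⁻¹)
    Q ⇌ D (K = 7.50, k = 0.00530 s⁻¹)
    G → X + Q (k = 56.0 s⁻¹)
    L + X ⇌ G (K = 170 M⁻¹, k = 1.40 × 10⁵ M⁻¹ s⁻¹)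
- Take Friday's with 2.0 × 10⁻⁵ M of X instead: the clearing time is 87.7 s, under 3.0 min, so I expect X free for about the last 92.3 s. That flask gives 33.5 % of Q and 26.3 % of Z, with L at 0 %.

(The earlier runs and the new flask are calculated on assumed constants; scatter was added.)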